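**Strategy**

Everything rests on cutting the side chain (Cα–Cε, counted from the cyclohexane ring) at two bonds of its E-trisubstituted alkene: Cγ–CH3 and Cδ–Cε, the latter leading to the quinone ring. Because Cγ=Cδ sits between the Cα–Cβ tether and the quinone-bound methylene Cε, a terminal alkyne can supply it: one flask adds methyl and aluminium syn across the alkyne and couples the alkenylalane with a chloromethyl-dimethoxybenzoquinone under nickel catalysis, fixing branch, geometry and the complete skeleton at quinone oxidation level. The precursor is the enantiopure (1R,3R)-butynyl-dimethyl-methylidenecyclohexane, made by an asymmetric Diels–Alder reaction and a Grob fragmentation; amine exchange and hydrolysis of the two methoxy groups finish the synthesis.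

Key step: step 11

Assumption: in step 3 one enantiomer of the bis(oxazoline) ligand is taken, on the square-planar chelate model, to leave open the dienophile face that leads to the (3aS,7R,7aS) adduct; that enantiomer is chosen by trial.

**Route**

Step 1
Reactants: 1 3-methylcyclopent-2-en-1-one
Product: 2 2-iodo-3-methylcyclopent-2-en-1-one
Conditions: I2 (1.5 equiv), pyridine, CH2Cl2, 0 °C to rt
Reagents that add atoms: iodine, II
Why: Pyridine adds reversibly to the enone β-carbon, the enolate is iodinated at C2 and pyridine is expelled again (α-iodination of an enone by addition–elimination), a sequence that a β-methyl group slows but does not block.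

Step 2
Reactants: 2 2-iodo-3-methylcyclopent-2-en-1-one
Product: 3 methyl 2-methyl-5-oxocyclopent-1-ene-1-carboxylate
Conditions: Pd(OAc)2 (5 mol %), PPh3 (10 mol %), CO (1 atm), Et3N, MeOH/DMF, 60 °C
Reagents that add atoms: carbon monoxide, [C-]#[O+]; methanol, CO
Why: Oxidative addition of zerovalent palladium into the alkenyl C–I bond, CO insertion and methanolysis of the acylpalladium species (palladium-catalysed alkoxycarbonylation) should install the ester at C2 without touching the enone.

Step 3
Reactants: 3 methyl 2-methyl-5-oxocyclopent-1-ene-1-carboxylate; 4 (E)-penta-1,3-diene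
Product: 5 methyl (3aS,7R,7aS)-3a,7-dimethyl-1-oxo-2,3,3a,4,7,7a-hexahydro-1H-indene-7a-carboxylate
Conditions: [Cu(t-Bu-box)](SbF6)2 (10 mol %, whichever enantiomer leads to 5, from CuCl2, AgSbF6 and 2,2'-(propane-2,2-diyl)bis(4-tert-butyl-4,5-dihydro-1,3-oxazole)), 4 (5 equiv), 4 Å MS, CH2Cl2, 0 °C to rt, sealed vessel
Reagents that add atoms: none
Why: Two-point binding of the β-keto ester to the divalent copper bis(oxazoline) cation activates the dienophile and fixes its plane, so that in this chiral-Lewis-acid-catalysed Diels–Alder reaction the diene should add with its CH2 terminus to the β-carbon (ortho regiochemistry), endo to the ring ketone (C7 methyl cis to C1, trans to the ester) and on the face left open by the tert-butyl groups, which together set C3a, C7 and C7a.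

Step 4
Reactants: 5 methyl (3aS,7R,7aS)-3a,7-dimethyl-1-oxo-2,3,3a,4,7,7a-hexahydro-1H-indene-7a-carboxylate
Product: 6 methyl (3aR,7R,7aS)-3a,7-dimethyl-1-oxooctahydro-1H-indene-7a-carboxylate
Conditions: H2 (1 atm), Pd/C (10 wt %), EtOAc, rt
Reagents that add atoms: none
Why: Heterogeneous hydrogenation should saturate the cis-disubstituted C5=C6 alkene, the only group reducible under these conditions, without creating or disturbing a stereocentre (the descriptor at C3a changes only through ligand priorities).

Step 5
Reactants: 6 methyl (3aR,7R,7aS)-3a,7-dimethyl-1-oxooctahydro-1H-indene-7a-carboxylate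
Product: 7 (1S,3aR,7R,7aR)-7a-(hydroxymethyl)-3a,7-dimethyloctahydro-1H-inden-1-ol
Conditions: LiAlH4 (2 equiv), THF, 0 °C to 50 °C; aqueous NaOH work-up
Reagents that add atoms: none
Why: LiAlH4 reduces the ketone and the neopentyl ester to the 1,3-diol (hydride reduction), with hydride expected to reach C1 from the convex face that carries the angular groups so that the hydroxyl lies anti to the new CH2OH, a stereocentre that is erased again in step 7.

Step 6
Reactants: 7 (1S,3aR,7R,7aR)-7a-(hydroxymethyl)-3a,7-dimethyloctahydro-1H-inden-1-ol
Product: 8 [(1S,3aR,7R,7aR)-1-hydroxy-3a,7-dimethyloctahydro-7aH-inden-7a-yl]methyl methanesulfonate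
Conditions: MsCl (1.05 equiv), Et3N (1.5 equiv), CH2Cl2, −30 °C to 0 °C
Reagents that add atoms: methanesulfonyl chloride, CS(=O)(=O)Cl
Why: With one equivalent of MsCl at low temperature the primary hydroxyl should be sulfonylated in preference to the more shielded secondary cyclopentanol (selective monomesylation of a 1,3-diol).

Step 7
Reactants: 8 [(1S,3aR,7R,7aR)-1-hydroxy-3a,7-dimethyloctahydro-7aH-inden-7a-yl]methyl methanesulfonate
Product: 9 3-[(1R,3R)-1,3-dimethyl-2-methylidenecyclohexyl]propanal
Conditions: KOt-Bu (1.1 equiv), THF, 0 °C; pH 7 buffer quench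
Reagents that add atoms: none
Why: Deprotonation of the C1 hydroxyl triggers a Grob fragmentation in which the C1–C7a bond breaks anti-periplanar to the freely rotating CH2–OMs bond, releasing the aldehyde and the ring methylidene in one stroke while the anti disposition of O1 and CH2OMs rules out oxetane closure and neither C3a nor C7 (the future ring C1 and C3) is touched.

Step 8
Reactants: 9 3-[(1R,3R)-1,3-dimethyl-2-methylidenecyclohexyl]propanal
Product: 10 (1R,3R)-1-(but-3-yn-1-yl)-1,3-dimethyl-2-methylidenecyclohexane
Conditions: dimethyl (1-diazo-2-oxopropyl)phosphonate (1.3 equiv), K2CO3 (2 equiv), MeOH, 0 °C to rt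
Reagents that add atoms: dimethyl (1-diazo-2-oxopropyl)phosphonate (Ohira–Bestmann reagent), COP(=O)(OC)C(=[N+]=[N-])C(C)=O
Why: Methanolysis of the reagent gives the dimethyl (diazomethyl)phosphonate anion, which olefinates the aldehyde to a diazoalkene that loses N2 and rearranges by 1,2-hydride shift to the terminal alkyne (Ohira–Bestmann homologation), under conditions mild enough to leave the methylidene and both stereocentres intact.

Step 9
Reactants: 11 1,2,4,5-tetramethoxybenzene
Product: 12 3-(chloromethyl)-1,2,4,5-tetramethoxybenzene
Conditions: (CH2O)n (0.9 equiv), conc. aq HCl, AcOH, rt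
Reagents that add atoms: formaldehyde (as paraformaldehyde), C=O; hydrogen chloride, Cl
Why: Either of the two equivalent free positions of this electron-rich arene should undergo Blanc chloromethylation under mild acid, and limiting formaldehyde holds the reaction at the mono-adduct.

Step 10
Reactants: 12 3-(chloromethyl)-1,2,4,5-tetramethoxybenzene
Product: 13 3-(chloromethyl)-2,5-dimethoxy-1,4-benzoquinone
Conditions: (NH4)2Ce(NO3)6 (2.5 equiv), MeCN/H2O (2:1), 0 °C, short reaction time
Reagents that add atoms: water, O
Why: Two one-electron oxidations by tetravalent cerium, attack of water at a para-related pair of methoxy-bearing carbons and loss of two molecules of methanol (oxidative demethylation) should give the para-quinone while the chloromethyl group survives the short, cold reaction.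

Step 11
Reactants: 10 (1R,3R)-1-(but-3-yn-1-yl)-1,3-dimethyl-2-methylidenecyclohexane; 13 3-(chloromethyl)-2,5-dimethoxy-1,4-benzoquinone; 14 trimethylaluminium
Product: 16 2,5-dimethoxy-3-{(2E)-5-[(1R,3R)-1,3-dimethyl-2-methylidenecyclohexyl]-3-methylpent-2-en-1-yl}-1,4-benzoquinone, via alkenylalane 15 (not isolated)
Conditions: 14 (2 equiv), Cp2ZrCl2 (0.25 equiv), CH2Cl2, 0 °C to rt; volatiles and excess AlMe3 removed in vacuo; THF, NiCl2(PPh3)2 (5 mol %) + n-BuLi (10 mol %), then 13 (0.9 equiv), −20 °C to 0 °C
Reagents that add atoms: none
Why: A methylzirconocene cation formed from Cp2ZrCl2 and AlMe3 adds its Zr–CH3 bond syn across the terminal alkyne of 10 with methyl going to the internal carbon Cγ, and Zr-to-Al exchange leaves the (E)-alkenyl(dimethyl)alane 15; zerovalent nickel, generated from NiCl2(PPh3)2 and two equivalents of n-BuLi, then inserts into the C–Cl bond of 13, takes the alkenyl group from aluminium and reductively eliminates to form Cδ–Cε with the alkene geometry retained. The closest known reaction type is zirconium-catalysed methylalumination of 1-alkynes (Negishi carboalumination) followed in the same flask by nickel-catalysed coupling of the alkenylalane with benzylic chlorides and chloromethylquinones, as practised for polyprenyl quinone side chains. No ring is closed and no stereocentre is made; C1 and C3 of the cyclohexane are remote and untouched. The step needs methyl delivery to Cγ, which the terminal alkyne secures sterically and electronically, and E geometry, which follows from syn addition and stereoretentive coupling. It needs the alkyne to react in preference to the ring methylidene, which is 1,1-disubstituted and flanked by a quaternary and a tertiary carbon and should therefore be inert to carbometalation. It needs coupling at carbon to outrun attack on the quinone, which is favoured by the activated C–Cl bond, by stripping excess AlMe3 before 13 is added, by THF as donor solvent and by low temperature.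

Step 12
Reactants: 16 2,5-dimethoxy-3-{(2E)-5-[(1R,3R)-1,3-dimethyl-2-methylidenecyclohexyl]-3-methylpent-2-en-1-yl}-1,4-benzoquinone; 17 3-methylbutan-1-amine
Product: 18 2-methoxy-5-[(3-methylbutyl)amino]-3-{(2E)-5-[(1R,3R)-1,3-dimethyl-2-methylidenecyclohexyl]-3-methylpent-2-en-1-yl}-1,4-benzoquinone
Conditions: 17 (1.5 equiv), EtOH, rt
Reagents that add atoms: none
Why: The primary amine should add to C5, the vinylogous-ester carbon next to the unsubstituted C6–H, and expel methoxide (addition–elimination on a methoxyquinone), whereas C2 is shielded by the C3 side chain and the amino group once installed deactivates the ring toward a second exchange.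

Step 13
Reactants: 18 2-methoxy-5-[(3-methylbutyl)amino]-3-{(2E)-5-[(1R,3R)-1,3-dimethyl-2-methylidenecyclohexyl]-3-methylpent-2-en-1-yl}-1,4-benzoquinone
Product: 20 metachromin H, via sodium quinonolate 19 (not isolated)
Conditions: 0.5 M aq NaOH, THF/MeOH, rt; then cold 1 M HCl to pH 3, 0 °C
Reagents that add atoms: sodium hydroxide, [Na+].[OH-]
Why: Hydroxide should add to C2 of the remaining vinylogous methyl ester (C2=C3–C4=O) and expel methoxide to give the vinylogous acid as its sodium salt (saponification of a methoxyquinone), which brief cold acidification protonates without isomerising the methylidene or the E alkene, while the far less electrophilic vinylogous amide at C5 is retained.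

**Compound list**

1 | 3-methylcyclopent-2-en-1-one | CC1=CC(=O)CC1 | starting material
2 | 2-iodo-3-methylcyclopent-2-en-1-one | CC1=C(I)C(=O)CC1 | intermediate
3 | methyl 2-methyl-5-oxocyclopent-1-ene-1-carboxylate | COC(=O)C1=C(C)CCC1=O | intermediate
4 | (E)-penta-1,3-diene | C=C/C=C/C | starting material
5 | methyl (3aS,7R,7aS)-3a,7-dimethyl-1-oxo-2,3,3a,4,7,7a-hexahydro-1H-indene-7a-carboxylate | COC(=O)[C@@]12[C@H](C)C=CC[C@]1(C)CCC2=O | intermediate
6 | methyl (3aR,7R,7aS)-3a,7-dimethyl-1-oxooctahydro-1H-indene-7a-carboxylate | COC(=O)[C@@]12[C@H](C)CCC[C@]1(C)CCC2=O | intermediate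
7 | (1S,3aR,7R,7aR)-7a-(hydroxymethyl)-3a,7-dimethyloctahydro-1H-inden-1-ol | OC[C@@]12[C@H](C)CCC[C@]1(C)CC[C@@H]2O | intermediate
8 | [(1S,3aR,7R,7aR)-1-hydroxy-3a,7-dimethyloctahydro-7aH-inden-7a-yl]methyl methanesulfonate | CS(=O)(=O)OC[C@@]12[C@H](C)CCC[C@]1(C)CC[C@@H]2O | intermediate
9 | 3-[(1R,3R)-1,3-dimethyl-2-methylidenecyclohexyl]propanal | C=C1[C@H](C)CCC[C@]1(C)CCC=O | intermediate
10 | (1R,3R)-1-(but-3-yn-1-yl)-1,3-dimethyl-2-methylidenecyclohexane | C=C1[C@H](C)CCC[C@]1(C)CCC#C | intermediate
11 | 1,2,4,5-tetramethoxybenzene | COc1cc(OC)c(OC)cc1OC | starting material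
12 | 3-(chloromethyl)-1,2,4,5-tetramethoxybenzene | COc1cc(OC)c(OC)c(CCl)c1OC | intermediate
13 | 3-(chloromethyl)-2,5-dimethoxy-1,4-benzoquinone | COC1=CC(=O)C(OC)=C(CCl)C1=O | intermediate
14 | trimethylaluminium | C[Al](C)C | starting material
15 | {(1E)-4-[(1R,3R)-1,3-dimethyl-2-methylidenecyclohexyl]-2-methylbut-1-en-1-yl}dimethylalumane | C=C1[C@H](C)CCC[C@]1(C)CC/C(C)=C/[Al](C)C | intermediate
16 | 2,5-dimethoxy-3-{(2E)-5-[(1R,3R)-1,3-dimethyl-2-methylidenecyclohexyl]-3-methylpent-2-en-1-yl}-1,4-benzoquinone | C=C1[C@H](C)CCC[C@]1(C)CC/C(C)=C/CC1=C(OC)C(=O)C=C(OC)C1=O | intermediate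
17 | 3-methylbutan-1-amine | CC(C)CCN | starting material
18 | 2-methoxy-5-[(3-methylbutyl)amino]-3-{(2E)-5-[(1R,3R)-1,3-dimethyl-2-methylidenecyclohexyl]-3-methylpent-2-en-1-yl}-1,4-benzoquinone | C=C1[C@H](C)CCC[C@]1(C)CC/C(C)=C/CC1=C(OC)C(=O)C=C(NCCC(C)C)C1=O | intermediate
19 | sodium salt of 20 at the C2 oxygen (sodium quinonolate) | C=C1[C@H](C)CCC[C@]1(C)CC/C(C)=C/CC1=C([O-])C(=O)C=C(NCCC(C)C)C1=O.[Na+] | intermediate
20 | metachromin H, 2-hydroxy-5-[(3-methylbutyl)amino]-3-{(2E)-5-[(1R,3R)-1,3-dimethyl-2-methylidenecyclohexyl]-3-methylpent-2-en-1-yl}-1,4-benzoquinone | C=C1[C@H](C)CCC[C@]1(C)CC/C(C)=C/CC1=C(O)C(=O)C=C(NCCC(C)C)C1=O | target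

**Step count**

Total: 13 steps. Longest linear sequence: 11 steps (steps 1–8, then 11–13); the quinone arm (steps 9 and 10) joins at step 11.

**Steps most likely to fail**

Step 3. The cycloaddition has to form two adjacent quaternary carbons at a tetrasubstituted dienophile, so it may be too slow for the chiral copper complex, the diene may oligomerise under Lewis acid, or facial discrimination may be poor. Fallback: setting out from 3 and 4, the cycloaddition is run without a chiral ligand under SnCl4 in CH2Cl2 at −20 °C, where regio- and endo-selectivity still come from the chelated dienophile. This gives 5 as a racemate, that is, together with its mirror image methyl (3aR,7S,7aR)-3a,7-dimethyl-1-oxo-2,3,3a,4,7,7a-hexahydro-1H-indene-7a-carboxylate F1. The two are separated by preparative chromatography on a chiral stationary phase, and the route is rejoined at 5.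

Step 11. Electron transfer from the alane or from low-valent nickel to the quinone, transfer of a methyl group from residual methylaluminium species, or addition of the alane to a quinone carbonyl may outrun cross-coupling. Fallback: setting out from 10, 14 and the benzylic chloride 12 already in hand, alane 15 is generated as before and coupled under the same nickel catalysis with 12, a standard partner for alkenylalanes that cannot be reduced. This should give 3-{(2E)-5-[(1R,3R)-1,3-dimethyl-2-methylidenecyclohexyl]-3-methylpent-2-en-1-yl}-1,2,4,5-tetramethoxybenzene F2. Oxidative demethylation with (NH4)2Ce(NO3)6 in MeCN/H2O at 0 °C, which isolated alkenes tolerate, then rejoins the route at 16.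

Step 7. If hydride delivery in step 5 gives the C1 epimer with the hydroxyl syn to CH2OMs, intramolecular O-alkylation to an oxetane can compete with fragmentation, and the strong base may also trigger aldol self-condensation of the aldehyde. Fallback: setting out from 8, Dess–Martin periodinane (NaHCO3, CH2Cl2) oxidises the secondary alcohol to [(3aR,7R,7aR)-3a,7-dimethyl-1-oxooctahydro-7aH-inden-7a-yl]methyl methanesulfonate F3, in which ring closure on oxygen is impossible. NaOMe in MeOH at 0 °C adds to the ketone, and the hemiketal alkoxide fragments with loss of mesylate to methyl 3-[(1R,3R)-1,3-dimethyl-2-methylidenecyclohexyl]propanoate F4. i-Bu2AlH in CH2Cl2 at −78 °C reduces the ester to the aldehyde, rejoining the route at 9.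

**Further compounds**

F1 | step 3 | methyl (3aR,7S,7aR)-3a,7-dimethyl-1-oxo-2,3,3a,4,7,7a-hexahydro-1H-indene-7a-carboxylate | COC(=O)[C@]12[C@@H](C)C=CC[C@@]1(C)CCC2=O
F2 | step 11 | 3-{(2E)-5-[(1R,3R)-1,3-dimethyl-2-methylidenecyclohexyl]-3-methylpent-2-en-1-yl}-1,2,4,5-tetramethoxybenzene | C=C1[C@H](C)CCC[C@]1(C)CC/C(C)=C/Cc1c(OC)c(OC)cc(OC)c1OC
F3 | step 7 | [(3aR,7R,7aR)-3a,7-dimethyl-1-oxooctahydro-7aH-inden-7a-yl]methyl methanesulfonate | CS(=O)(=O)OC[C@@]12[C@H](C)CCC[C@]1(C)CCC2=O
F4 | step 7 | methyl 3-[(1R,3R)-1,3-dimethyl-2-methylidenecyclohexyl]propanoate | C=C1[C@H](C)CCC[C@]1(C)CCC(=O)OC
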